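**Easy step.** The flask's initiator is 2.5 mol% of 2.0 M free monomer, so [initiator] is 0.0500 M.

in all of them: stray impurity 15 mM

| flask | free monomer | transfer agent | protic impurity | initiator | remark | time |
|---|---|---|---|---|---|---|
| south | 2 M | 0.060 M | 0.020 M | 2.5 mol% | run made earlier |  |
| south-east | 2 M | 0.060 M | 0.080 M | 2.5 mol% | run made earlier |  |
| south-west | 2 M | 0.060 M | 0.040 M | 3.8 mol% | run made earlier |  |
| flask | 2.0 M | 0.0600 M | 0.0400 M | 2.5 mol% |  | 10 d |

| run | time / d | monomer in chains / % | free monomer / % |
|---|---|---|---|
| south | 2.50 | 68 | 33 |
| south | 5.00 | 81 | 19 |
| south | 8.00 | 87 | 17 |
| south | 10.0 | 82 | 14 |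
| south-east | 2.50 | 67 | 26 |
| south-east | 5.00 | 78 | 19 |
| south-east | 8.00 | 82 | 17 |
| south-east | 10.0 | 83 | 11 |
| south-west | 2.50 | 87 | 14 |
| south-west | 5.00 | 95 | 7 |
| south-west | 8.00 | 95 | 2 |
| south-west | 10.0 | 98 | 1 |

(each reading ± 1.5 percentage points)

- the average divides the monomer in chains by the number of chains begun, living and dead together
- the numbers in the tables scatter by 1.5 percentage points (one standard deviation)
- the earlier runs do not show the number of chains; that part of a forecast is a guess

* whether the average number of monomer units in a chain (chains begun, living or dead) reaches 20 by 10 d (yes / no)
* average number of monomer units in a chain (chains begun, living or dead) at 10 d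

**Bench rule.** The bench rule counts one chain per initiator, so length is monomer in chains over initiator charged. South and south-east read 82% and 83% in chains at 10.0 d, and the flask's [protic impurity] lies between theirs. Taking 82.5% gives a first length of 33.0.

**Its border.** The rule needs [stray impurity]/[initiator] to be small, but here it is 0.300. From south to south-west, both initiator and [protic impurity] change, and ln(1/free monomer) at 2.50 d reads 1.77 times higher. The initiator charges stand at 1.52, and the charges less stray impurity at 1.74. Provided [protic impurity] moves it little, the reading sides with the second ratio, so the quantity to carry is the live charge, initiator charged less stray impurity, the limiting reagent for chains: 0.0350 M.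

**Second round.** From south to south-east, [protic impurity] rises from 0.020 M to 0.080 M; free monomer reads 33% and 26% at 2.50 d, but 19% and 19% at 5.00 d, so no lasting gain in growing ends shows. South's free monomer still reads 14% at 10.0 d, so ends seem lost, not renewed. This reckoning therefore guesses chains begun equal the live charge, and the length becomes 47.1, past the wanted length.

**The forecast.** The forecast answers no, with 15 units, between 11 and 22. Of the protic impurity it says “probably exchanges and starts new chains”. Its count of about 0.11 M chains against the live charge is where the two part.

**The flask.** The flask answers yes, with 48.0 units at 10 d.

    free monomer + initiator → living end + monomer in chains (k = 0.0810 /M/h)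
    free monomer + living end → monomer in chains + living end, rate k2*[living end]*[free monomer] (k = 1.10 /M/h)
    living end + transfer agent → dead chain (kL = 0.480 /M/h)
    initiator + stray impurity → spent initiator (k = 1600 /M/h)
    protic impurity + free monomer → quenched substrate (k = 0.100 /M/h)

**Live charge.** Monomer in chains, 84.0%, over the live charge gives 48.0. At 1.06 d the half-life of living end against transfer agent is 1.3 d, shorter than the run, and at 10.0 d the half-life of free monomer by growth stands at 28 d, longer than the run. Free monomer stands at 14.0% then and 12.9% at 100 d. With half the free monomer and other amounts as they are, this flask's share in chains over the same live charge gives 24.0, and that simulated run gives 23.6.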